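## Retrosynthetic overview

1. Target 21 ⇐ acetylation of allylic alcohol 20 ⇐ ligand-controlled nickel/chromium coupling of alkenyl bromide 11 (ring fragment) with aldehyde 19 (chain fragment), which sets the carbinol centre.
2. Ring fragment 11: the bold step is a one-flask copper-catalysed asymmetric conjugate methylation / enolate C-methylation of the achiral 2-alkylcyclohexenone 5. It sets both ring stereocentres at once (catalyst control at the tertiary centre, anti-alkylation at the quaternary centre), with no chiral pool and no 1,3-dione alkylation.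
3. The enone is then moved into place by desaturation, MeLi addition and oxidative 1,3-transposition; 5 itself comes from 2-iodocyclohexenone 3 and iodide 2 by Negishi coupling.
4. Chain fragment 19 comes from (E)-geranylacetone 12: the methyl ketone is turned into the butenolide, then the terminal alkene is cleaved to the aldehyde.
5. Ring order: the carbocycle is bought as 3 and only decorated; the butenolide is closed in step 8; the fragments are joined in step 11.

Assumption: geranylacetone is bought as the isomerically pure (E) grade, and where the sense of induction of a chiral ligand is stated, the antipodal ligand is taken if it proves opposite.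

## Route

Step 1
Reactants: 1 3-bromobut-3-en-1-ol
Product: 2 2-bromo-4-iodobut-1-ene
Conditions: I2, PPh3, imidazole, CH2Cl2, 0 → 25 °C
Reagents that add atoms: iodine, II
Why: Appel-type iodination: the alcohol is activated as an alkoxyphosphonium ion and displaced by iodide (SN2 at a primary carbon), the alkenyl bromide being inert.

Step 2
Reactants: 2 2-bromo-4-iodobut-1-ene; 3 2-iodocyclohex-2-en-1-one
Product: 5 2-(3-bromobut-3-en-1-yl)cyclohex-2-en-1-one, via alkylzinc iodide 4 (not isolated)
Conditions: Zn dust, LiCl, THF, 35 °C; then 3, PdCl2[P(2-furyl)3]2 (3 mol %), THF–DMF, 25 °C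
Reagents that add atoms: none
Why: Zinc inserts only into the alkyl C–I bond, and the Negishi coupling is chemoselective because zerovalent palladium adds to the α-iodoenone C–I bond much faster than to the unactivated alkenyl bromide.

Step 3
Reactants: 5 2-(3-bromobut-3-en-1-yl)cyclohex-2-en-1-one
Product: 8 (2R,3R)-2-(3-bromobut-3-en-1-yl)-2,3-dimethylcyclohexan-1-one, via aluminium enolate 6 (not isolated), via lithium aluminate enolate 7 (not isolated)
Conditions: Me3Al (1.5 equiv), Cu thiophene-2-carboxylate Cu(O2CC4H3S) (5 mol %), phosphoramidite from 1,1′-bi-2-naphthol and bis(1-phenylethyl)amine (10 mol %, axis and both centres of like configuration, enantiomer chosen for the (3R) product), Et2O, −30 °C; then MeLi (1.5 equiv), THF, −30 °C; then MeI (5 equiv), HMPA, −30 → 25 °C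
Reagents that add atoms: trimethylaluminium, C[Al](C)C; iodomethane, CI
Why: Tandem copper-catalysed asymmetric conjugate addition–enolate alkylation: the chiral monovalent copper–phosphoramidite complex transfers methyl from Me3Al to one face of C3 (sets 3R), and the regiodefined enolate, activated as its lithium aluminate, is C-methylated anti to the C3 methyl (held pseudo-axial by A1,2 strain), so the quaternary C2 centre forms with the two methyl groups trans (2R).

Step 4
Reactants: 8 (2R,3R)-2-(3-bromobut-3-en-1-yl)-2,3-dimethylcyclohexan-1-one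
Product: 9 (5R,6R)-6-(3-bromobut-3-en-1-yl)-5,6-dimethylcyclohex-2-en-1-one
Conditions: IBX (1.8 equiv), DMSO–fluorobenzene, 65 °C
Reagents that add atoms: none
Why: IBX α,β-dehydrogenation (Nicolaou conditions) can only take place on the CH2 side because the other α-carbon is quaternary, and limiting oxidant and temperature stops at the enone, so neither stereocentre is touched.

Step 5
Reactants: 9 (5R,6R)-6-(3-bromobut-3-en-1-yl)-5,6-dimethylcyclohex-2-en-1-one
Product: 10 (5R,6R)-6-(3-bromobut-3-en-1-yl)-1,5,6-trimethylcyclohex-2-en-1-ol (both C1 epimers)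
Conditions: MeLi, Et2O, −78 °C; then H2O
Reagents that add atoms: methyllithium, [Li]C
Why: 1,2-addition of MeLi to the enone carbonyl (hard nucleophile, no α′ proton to remove, alkenyl bromide inert at −78 °C) gives the tertiary allylic alcohol, whose new centre is of no consequence because it becomes sp2 in step 6.

Step 6
Reactants: 10 (5R,6R)-6-(3-bromobut-3-en-1-yl)-1,5,6-trimethylcyclohex-2-en-1-ol
Product: 11 (4R,5R)-4-(3-bromobut-3-en-1-yl)-3,4,5-trimethylcyclohex-2-en-1-one
Conditions: pyridinium chlorochromate (C5H5NH)[CrO3Cl] (2 equiv), 4 Å molecular sieves, CH2Cl2, 25 °C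
Reagents that add atoms: pyridinium chlorochromate, [O-][Cr](Cl)(=O)=O.c1cc[nH+]cc1
Why: Dauben–Babler oxidative 1,3-transposition: the tertiary allylic chromate ester undergoes a [3,3] shift and the resulting secondary chromate is oxidised, giving the β-methyl enone while the quaternary and tertiary centres (now C4 and C5) are untouched.

Step 7
Reactants: 12 (5E)-6,10-dimethylundeca-5,9-dien-2-one ((E)-geranylacetone)
Product: 14 (5E)-1-bromo-6,10-dimethylundeca-5,9-dien-2-one, via silyl enol ether 13 (not isolated)
Conditions: LiN(iPr)2, Me3SiCl, THF, −78 °C; then NBS, −78 → 0 °C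
Reagents that add atoms: N-bromosuccinimide, O=C1CCC(=O)N1Br
Why: Kinetic deprotonation on the CH3 side with in situ silylation gives the terminal silyl enol ether, which NBS brominates far faster than it attacks the trisubstituted alkenes (regioselective α-bromination through a silyl enol ether).

Step 8
Reactants: 14 (5E)-1-bromo-6,10-dimethylundeca-5,9-dien-2-one
Product: 16 4-[(3E)-4,8-dimethylnona-3,7-dien-1-yl]furan-2(5H)-one, via keto phosphonoacetate 15 (not isolated)
Conditions: (EtO)2P(O)CH2CO2H, K2CO3, MeCN, 25 °C; then LiBr, Et3N, 25 °C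
Reagents that add atoms: (diethoxyphosphoryl)acetic acid, CCOP(=O)(OCC)CC(=O)O
Why: Carboxylate SN2 displacement of the α-bromide followed by intramolecular Horner–Wadsworth–Emmons olefination under mild LiBr/Et3N conditions closes the butenolide, the ring enforcing the alkene geometry.

Step 9
Reactants: 16 4-[(3E)-4,8-dimethylnona-3,7-dien-1-yl]furan-2(5H)-one
Product: 18 4-[(3E)-6-(3,3-dimethyloxiran-2-yl)-4-methylhex-3-en-1-yl]furan-2(5H)-one (racemic at the oxirane), via bromohydrin 17 (not isolated)
Conditions: NBS, THF–H2O (4:1), 0 °C; then K2CO3, MeOH, 0 → 25 °C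
Reagents that add atoms: water, O
Why: van Tamelen bromohydrin formation is selective for the terminal trisubstituted alkene (most exposed in aqueous medium; the butenolide alkene is electron-poor), water opening the bromonium ion at the tertiary carbon, and carbonate then closes the epoxide, whose stereocentre is removed in step 10.

Step 10
Reactants: 18 4-[(3E)-6-(3,3-dimethyloxiran-2-yl)-4-methylhex-3-en-1-yl]furan-2(5H)-one
Product: 19 (4E)-4-methyl-7-(5-oxo-2,5-dihydrofuran-3-yl)hept-4-enal
Conditions: H5IO6, THF–H2O, 0 → 25 °C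
Reagents that add atoms: none
Why: Periodic acid hydrates the epoxide and cleaves the resulting glycol (Malaprade cleavage) to the aldehyde and acetone without affecting the alkenes or the lactone.

Step 11
Reactants: 11 (4R,5R)-4-(3-bromobut-3-en-1-yl)-3,4,5-trimethylcyclohex-2-en-1-one; 19 (4E)-4-methyl-7-(5-oxo-2,5-dihydrofuran-3-yl)hept-4-enal
Product: 20 (4R,5R)-4-[(4R,7E)-4-hydroxy-7-methyl-3-methylidene-10-(5-oxo-2,5-dihydrofuran-3-yl)dec-7-en-1-yl]-3,4,5-trimethylcyclohex-2-en-1-one
Conditions: CrCl2 (3 equiv), N-[2-((4S)-4-isopropyl-4,5-dihydrooxazol-2-yl)-6-methylphenyl]methanesulfonamide (3.3 equiv), Et3N, NiCl2·(2,9-dimethyl-1,10-phenanthroline) (5 mol %), THF, 25 °C; then H2O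
Reagents that add atoms: none
Why: Asymmetric Nozaki–Hiyama–Kishi coupling: zerovalent nickel activates the alkenyl bromide, transmetallation gives an alkenylchromium species that adds only to the aldehyde (enone and butenolide are tolerated), and the chromium-bound chiral sulfonamide–oxazoline ligand directs addition to the Si face of the aldehyde, giving the (4R)-carbinol under reagent control.

Step 12
Reactants: 20 (4R,5R)-4-[(4R,7E)-4-hydroxy-7-methyl-3-methylidene-10-(5-oxo-2,5-dihydrofuran-3-yl)dec-7-en-1-yl]-3,4,5-trimethylcyclohex-2-en-1-one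
Product: 21 (4R,7E)-7-methyl-3-methylidene-10-(5-oxo-2,5-dihydrofuran-3-yl)-1-[(1R,6R)-1,2,6-trimethyl-4-oxocyclohex-2-en-1-yl]dec-7-en-4-yl acetate (target)
Conditions: Ac2O, pyridine, 4-(dimethylamino)pyridine (5 mol %), CH2Cl2, 0 → 25 °C
Reagents that add atoms: acetic anhydride, CC(=O)OC(C)=O
Why: Nucleophile-catalysed acetylation of the secondary allylic alcohol does not break the C–O bond, so the (4R) configuration is retained.

## Compound list

1 | 3-bromobut-3-en-1-ol | OCCC(Br)=C | starting material
2 | 2-bromo-4-iodobut-1-ene | ICCC(Br)=C | intermediate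
3 | 2-iodocyclohex-2-en-1-one | O=C1CCCC=C1I | starting material
4 | (3-bromobut-3-en-1-yl)zinc iodide | I[Zn]CCC(Br)=C | intermediate
5 | 2-(3-bromobut-3-en-1-yl)cyclohex-2-en-1-one | O=C1CCCC=C1CCC(Br)=C | intermediate
6 | {[(3R)-2-(3-bromobut-3-en-1-yl)-3-methylcyclohex-1-en-1-yl]oxy}dimethylaluminium | C=C(Br)CCC1=C(O[Al](C)C)CCC[C@H]1C | intermediate
7 | lithium {[(3R)-2-(3-bromobut-3-en-1-yl)-3-methylcyclohex-1-en-1-yl]oxy}trimethylaluminate | [Li+].C=C(Br)CCC1=C(O[Al-](C)(C)C)CCC[C@H]1C | intermediate
8 | (2R,3R)-2-(3-bromobut-3-en-1-yl)-2,3-dimethylcyclohexan-1-one | C=C(Br)CC[C@@]1(C)C(=O)CCC[C@H]1C | intermediate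
9 | (5R,6R)-6-(3-bromobut-3-en-1-yl)-5,6-dimethylcyclohex-2-en-1-one | C=C(Br)CC[C@@]1(C)C(=O)C=CC[C@H]1C | intermediate
10 | (5R,6R)-6-(3-bromobut-3-en-1-yl)-1,5,6-trimethylcyclohex-2-en-1-ol (both C1 epimers) | C=C(Br)CC[C@@]1(C)C(C)(O)C=CC[C@H]1C | intermediate
11 | (4R,5R)-4-(3-bromobut-3-en-1-yl)-3,4,5-trimethylcyclohex-2-en-1-one | C=C(Br)CC[C@@]1(C)C(C)=CC(=O)C[C@H]1C | intermediate
12 | (5E)-6,10-dimethylundeca-5,9-dien-2-one | CC(=O)CC/C=C(\C)CCC=C(C)C | starting material
13 | trimethyl{[(5E)-6,10-dimethylundeca-1,5,9-trien-2-yl]oxy}silane | C=C(O[Si](C)(C)C)CC/C=C(\C)CCC=C(C)C | intermediate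
14 | (5E)-1-bromo-6,10-dimethylundeca-5,9-dien-2-one | BrCC(=O)CC/C=C(\C)CCC=C(C)C | intermediate
15 | (5E)-6,10-dimethyl-2-oxoundeca-5,9-dien-1-yl (diethoxyphosphoryl)acetate | CCOP(=O)(OCC)CC(=O)OCC(=O)CC/C=C(\C)CCC=C(C)C | intermediate
16 | 4-[(3E)-4,8-dimethylnona-3,7-dien-1-yl]furan-2(5H)-one | O=C1C=C(CC/C=C(\C)CCC=C(C)C)CO1 | intermediate
17 | 4-[(3E)-7-bromo-8-hydroxy-4,8-dimethylnon-3-en-1-yl]furan-2(5H)-one (racemic) | O=C1C=C(CC/C=C(\C)CCC(Br)C(C)(C)O)CO1 | intermediate
18 | 4-[(3E)-6-(3,3-dimethyloxiran-2-yl)-4-methylhex-3-en-1-yl]furan-2(5H)-one (racemic) | O=C1C=C(CC/C=C(\C)CCC2OC2(C)C)CO1 | intermediate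
19 | (4E)-4-methyl-7-(5-oxo-2,5-dihydrofuran-3-yl)hept-4-enal | O=CCC/C(C)=C/CCC1=CC(=O)OC1 | intermediate
20 | (4R,5R)-4-[(4R,7E)-4-hydroxy-7-methyl-3-methylidene-10-(5-oxo-2,5-dihydrofuran-3-yl)dec-7-en-1-yl]-3,4,5-trimethylcyclohex-2-en-1-one | C=C(CC[C@@]1(C)C(C)=CC(=O)C[C@H]1C)[C@@H](CC/C(C)=C/CCC1=CC(=O)OC1)O | intermediate
21 | (4R,7E)-7-methyl-3-methylidene-10-(5-oxo-2,5-dihydrofuran-3-yl)-1-[(1R,6R)-1,2,6-trimethyl-4-oxocyclohex-2-en-1-yl]dec-7-en-4-yl acetate | C=C(CC[C@@]1(C)C(C)=CC(=O)C[C@H]1C)[C@@H](CC/C(C)=C/CCC1=CC(=O)OC1)OC(C)=O | target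

## Step count and risks

Total step count: 12. Longest linear sequence: 8 steps (steps 1–6, 11, 12); the chain branch is steps 7–10.

Steps most likely to fail:

**Step 2.** The organozinc may form sluggishly, or palladium may start to engage the alkenyl bromide and give oligomers. The fallback sets out from compound 2 and comes back at compound 5; it makes the ring the nucleophile instead of the electrophile. Birch reduction of bought 2-methoxybenzoic acid F1 (Li, NH3–THF, −78 °C, excess metal quenched with isoprene) and alkylation of the carboxylate-stabilised enolate with 2 give 1-(3-bromobut-3-en-1-yl)-2-methoxycyclohexa-2,5-diene-1-carboxylic acid F2. Aqueous HCl at reflux then hydrolyses the enol ether, decarboxylates the β-keto acid and moves the alkene into conjugation, delivering enone 5.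

**Step 3.** The enantioselectivity with a 2-alkyl group larger than methyl, and the C-methylation of a hindered aluminium enolate to a quaternary centre, are both uncertain. The fallback sets out from compound 2 and comes back at compound 9; chiral-pool substrate control replaces catalysis. Bought (5R)-5-methylcyclohex-2-en-1-one F3 is deprotonated at C6 (LiN(iPr)2, THF, −78 °C) and alkylated with 2 (HMPA) trans to the methyl group, giving (5R,6S)-6-(3-bromobut-3-en-1-yl)-5-methylcyclohex-2-en-1-one F4. A second kinetic deprotonation and MeI, which again enters anti to the C5 methyl, give enone 9 directly, so steps 2 to 4 are bypassed.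

**Step 11.** There is no substrate bias at the new carbinol centre, so the outcome rests wholly on the ligand, and the bromide is less reactive than the usual iodide. The fallback sets out from compounds 11 and 19 and comes back at compound 20; resolution replaces ligand control. Ligand-free coupling (CrCl2, NiCl2 1 mol %, DMF, 25 °C) gives the 1:1 (4RS)-alcohol mixture F5. Sharpless kinetic resolution (Ti(OiPr)4, L-(+)-diisopropyl tartrate, tBuOOH 0.6 equiv, CH2Cl2, −20 °C) epoxidises the fast-reacting (4S) epimer to the (1S)-epoxy alcohol F6 and leaves the (4R)-alcohol 20, at most half of the material, which is separated by chromatography.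

Further compounds

F1 | step 2 | 2-methoxybenzoic acid (bought) | COc1ccccc1C(=O)O
F2 | step 2 | 1-(3-bromobut-3-en-1-yl)-2-methoxycyclohexa-2,5-diene-1-carboxylic acid (racemic) | OC(=O)C1(CCC(Br)=C)C=CCC=C1OC
F3 | step 3 | (5R)-5-methylcyclohex-2-en-1-one (bought) | O=C1C=CC[C@@H](C)C1
F4 | step 3 | (5R,6S)-6-(3-bromobut-3-en-1-yl)-5-methylcyclohex-2-en-1-one | C=C(Br)CC[C@@H]1C(=O)C=CC[C@H]1C
F5 | step 11 | (4R,5R)-4-[(4RS,7E)-4-hydroxy-7-methyl-3-methylidene-10-(5-oxo-2,5-dihydrofuran-3-yl)dec-7-en-1-yl]-3,4,5-trimethylcyclohex-2-en-1-one | C=C(CC[C@@]1(C)C(C)=CC(=O)C[C@H]1C)C(O)CC/C(C)=C/CCC1=CC(=O)OC1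
F6 | step 11 | (4R,5R)-4-(2-{2-[(1S,4E)-1-hydroxy-4-methyl-7-(5-oxo-2,5-dihydrofuran-3-yl)hept-4-en-1-yl]oxiran-2-yl}ethyl)-3,4,5-trimethylcyclohex-2-en-1-one (oxirane carbon as formed) | O1CC1(CC[C@@]2(C)C(C)=CC(=O)C[C@H]2C)[C@H](CC/C(C)=C/CCC3=CC(=O)OC3)O
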